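**Retrosynthetic overview**
1. 22 ⇐ 21 (C2 carbinol → ketone) ⇐ 20. The oxirane is the second ring and is formed last, by O-atom transfer to the ring C3=C4 olefin from the face of an allylic C2–OH. 20 ⇐ enone 19.
2. 19 ⇐ acyclic (3Z,6Z)-farnesane ketoaldehyde 17. The carbocycle is the first ring and closes C1→C6. Electrophilic C1 takes the C6=C7 π bond and the bisabolyl-type charge at C7 is discharged by loss of H-14 (β-bisabolene mode). This is run as an asymmetric carbonyl–ene reaction that sets C1 and C6 together.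
3. 17 ⇐ chloromethyl ketone 16 ⇐ (Z)-alkenyl iodide 13 + C1–C2 unit 14.
4. 13 ⇐ 11 ⇐ one-pot union of alkynol 5, a methyl Grignard (C14) and allylic bromide 9. This fixes both Z olefins.
5. 5 ⇐ aldehyde 2 + silylacetylene 3 (sets C8). 9 ⇐ but-2-yn-1-ol 6.

Assumption: locants follow the farnesane chain (C1 = CH–OAc, C2 = ketone C, C3 = C–CH3 (C15), C4 = oxirane CH, C5 = CH2, C6 = ring CH, C7(=C14H2), C8 = CH–OAng, C9–C13 = prenyl); the ligand antipodes quoted follow the accepted facial models, and the mirror-image ligand would be used if a test run showed the opposite sense.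

Step 1
Reactants: 1 4-methylpent-3-en-1-ol
Product: 2 4-methylpent-3-enal
Conditions: TEMPO (10 mol %), PhI(OAc)2 (1.1 equiv), CH2Cl2, 0 °C to rt; used as a dried solution
Reagents that add atoms: none
Why: The oxoammonium (TEMPO/PhI(OAc)2) oxidation stops at the aldehyde and needs no base, so the β,γ-olefin does not move into conjugation; no stereocentre is formed.

Step 2
Reactants: 2 4-methylpent-3-enal; 3 ethynyltrimethylsilane
Product: 5 (3S)-6-methylhept-5-en-1-yn-3-ol, via C-silyl alkynol 4 (not isolated)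
Conditions: 3 (3 equiv), Me2Zn (3 equiv), (R,R)-ProPhenol (10 mol %), Ph3P=O (20 mol %), toluene, 4 °C; then K2CO3, MeOH, rt; aq NH4Cl
Reagents that add atoms: none
Why: The dinuclear zinc–ProPhenol asymmetric alkynylation delivers the alkynylzinc to the Re face of 2 and sets C8 as S, and methanolysis of the C–Si bond in the same flask frees the terminal alkyne.

Step 3
Reactants: 6 but-2-yn-1-ol
Product: 8 (2Z)-3-iodobut-2-en-1-ol, via cyclic alkenylalanate 7 (not isolated)
Conditions: Red-Al, THF, 0 °C to rt; then I2, −78 to 0 °C; Rochelle salt work-up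
Reagents that add atoms: iodine, II
Why: Hydroxyl-directed trans-hydroalumination of the propargylic alcohol gives the five-membered alanate 7, and its C–Al bond is iodinated with retention, so I ends cis to CH2OH (the future Z C3=C4 olefin).

Step 4
Reactants: 8 (2Z)-3-iodobut-2-en-1-ol
Product: 9 (2Z)-1-bromo-3-iodobut-2-ene
Conditions: CBr4, PPh3, CH2Cl2, 0 °C
Reagents that add atoms: carbon tetrabromide, BrC(Br)(Br)Br
Why: The Appel reaction brominates the primary allylic alcohol by a neutral SN2 path, without allylic transposition or loss of olefin geometry.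

Step 5
Reactants: 5 (3S)-6-methylhept-5-en-1-yn-3-ol; 9 (2Z)-1-bromo-3-iodobut-2-ene
Product: 11 (5S,6Z,9Z)-10-iodo-2,6-dimethylundeca-2,6,9-trien-5-ol, via chelated alkenylmagnesium 10 (not isolated)
Conditions: MeMgBr (2.3 equiv), CuI (20 mol %), THF, −10 °C to rt; then 9 (1.4 equiv), −20 °C to rt; aq NH4Cl
Reagents that add atoms: methylmagnesium bromide, C[Mg]Br
Why: Copper-catalysed anti-carbomagnesiation of the propargylic alkoxide puts CH3 (C14) on the carbinol-side alkyne carbon and Mg on the terminal carbon, held cis to C8 by chelation, and copper-catalysed SN2 allylation with retention then gives C6=C7 with C14H3 trans to C5 and leaves C8 untouched.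

Step 6
Reactants: 11 (5S,6Z,9Z)-10-iodo-2,6-dimethylundeca-2,6,9-trien-5-ol; 12 angelic anhydride [(2Z)-2-methylbut-2-enoic anhydride]
Product: 13 (5S,6Z,9Z)-10-iodo-2,6-dimethylundeca-2,6,9-trien-5-yl (2Z)-2-methylbut-2-enoate
Conditions: LiHMDS (1.1 equiv), THF, −20 °C; then 12 (1.3 equiv), −20 to 0 °C; aq NH4Cl
Reagents that add atoms: none
Why: O-acylation of the lithium alkoxide by the anhydride at low temperature avoids the nucleophilic catalysts that isomerise angelates to tiglates, and the C–O bond at C8 is not touched.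

Step 7
Reactants: 13 (5S,6Z,9Z)-10-iodo-2,6-dimethylundeca-2,6,9-trien-5-yl (2Z)-2-methylbut-2-enoate; 14 2-chloro-N-methoxy-N-methylacetamide
Product: 16 (5S,6Z,9Z)-12-chloro-2,6,10-trimethyl-11-oxododeca-2,6,9-trien-5-yl (2Z)-2-methylbut-2-enoate, via alkenylmagnesium chloride 15 (not isolated)
Conditions: i-PrMgCl·LiCl (1.15 equiv), THF, −25 °C; then 14 (1.3 equiv), −25 to 0 °C; aq NH4Cl
Reagents that add atoms: none
Why: Iodine–magnesium exchange at sp2 carbon goes with retention and spares the hindered enoate at −25 °C, and the Weinreb ketone synthesis stops at the ketone, giving the Z enone with C2 cis to C5.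

Step 8
Reactants: 16 (5S,6Z,9Z)-12-chloro-2,6,10-trimethyl-11-oxododeca-2,6,9-trien-5-yl (2Z)-2-methylbut-2-enoate
Product: 17 (5S,6Z,9Z)-2,6,10-trimethyl-11,12-dioxododeca-2,6,9-trien-5-yl (2Z)-2-methylbut-2-enoate
Conditions: DMSO, NaI (20 mol %), NaHCO3 (2 equiv), 30 °C; extraction, azeotropic drying (toluene), 4 Å MS; used crude
Reagents that add atoms: dimethyl sulfoxide, CS(C)=O
Why: Kornblum oxidation of an α-halo ketone (iodide-relayed alkoxysulfonium salt, then bicarbonate-induced loss of Me2S) gives the α-ketoaldehyde near room temperature with no reagent that attacks olefins.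

Step 9
Reactants: 17 (5S,6Z,9Z)-2,6,10-trimethyl-11,12-dioxododeca-2,6,9-trien-5-yl (2Z)-2-methylbut-2-enoate
Product: 19 (3S)-2-[(1S,2S)-2-acetoxy-4-methyl-3-oxocyclohex-4-en-1-yl]-6-methylhepta-1,5-dien-3-yl (2Z)-2-methylbut-2-enoate, via hydroxy enone 18 (not isolated)
Conditions: [Cu((S,S)-t-Bu-box)](SbF6)2 (10 mol %), 4 Å MS, CH2Cl2, 0 °C to rt; then pyridine, Ac2O, DMAP (cat.), 0 °C
Reagents that add atoms: acetic anhydride, CC(=O)OC(C)=O
Why: Proposed new method: an intramolecular type-I carbonyl–ene (concerted Prins) closure of an enone-glyoxal, modelled on Cu(II)–bis(oxazoline) glyoxylate–ene reactions and Cu(II)–box cyclisations of unsaturated α-keto esters; the 1,2-dicarbonyl chelates square-planar Cu(II) and the ligand leaves the aldehyde Si face open (C1 = S); the equatorial chelated C1–O and the C14 methyl lying trans to C5 fit only the trans-decalin-like transition state, so C6 (S) forms trans to C1–O and only H-14 is transferred; A1,3 strain keeps H-8 in the olefin plane and the C9 chain on the face opposite to attack, which matches 8S; acetylation in the same flask blocks tautomerisation to the diosphenol.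

Step 10
Reactants: 19 (3S)-2-[(1S,2S)-2-acetoxy-4-methyl-3-oxocyclohex-4-en-1-yl]-6-methylhepta-1,5-dien-3-yl (2Z)-2-methylbut-2-enoate
Product: 20 (3S)-2-[(1S,2S,3S)-2-acetoxy-3-hydroxy-4-methylcyclohex-4-en-1-yl]-6-methylhepta-1,5-dien-3-yl (2Z)-2-methylbut-2-enoate
Conditions: CeCl3·7H2O, NaBH4, MeOH, −78 °C
Reagents that add atoms: none
Why: In the Luche 1,2-reduction, axial hydride delivery to the half-chair with both substituents equatorial gives the pseudo-equatorial C2–OH, cis to the side chain and trans to OAc (as in carvone → cis-carveol), and both esters survive.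

Step 11
Reactants: 20 (3S)-2-[(1S,2S,3S)-2-acetoxy-3-hydroxy-4-methylcyclohex-4-en-1-yl]-6-methylhepta-1,5-dien-3-yl (2Z)-2-methylbut-2-enoate
Product: 21 (3S)-2-[(1R,2R,3S,4S,6S)-3-acetoxy-2-hydroxy-1-methyl-7-oxabicyclo[4.1.0]heptan-4-yl]-6-methylhepta-1,5-dien-3-yl (2Z)-2-methylbut-2-enoate
Conditions: VO(acac)2 (3 mol %), t-BuOOH (1.3 equiv, decane), CH2Cl2, 0 °C
Reagents that add atoms: tert-butyl hydroperoxide, CC(C)(C)OO
Why: In the vanadium-catalysed hydroxyl-directed epoxidation, the peroxovanadate bound to C2–O transfers oxygen only to the allylic C3=C4 olefin and only syn to that hydroxyl; this sets C3 and C4 with the oxirane cis to the side chain and trans to OAc, the face that nucleophilic epoxidation of 19 would not give, while the prenyl, methylidene and angelate olefins are untouched.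

Step 12
Reactants: 21 (3S)-2-[(1R,2R,3S,4S,6S)-3-acetoxy-2-hydroxy-1-methyl-7-oxabicyclo[4.1.0]heptan-4-yl]-6-methylhepta-1,5-dien-3-yl (2Z)-2-methylbut-2-enoate
Product: 22 (3S)-2-[(1S,3S,4S,6S)-3-acetoxy-1-methyl-2-oxo-7-oxabicyclo[4.1.0]heptan-4-yl]-6-methylhepta-1,5-dien-3-yl (2Z)-2-methylbut-2-enoate (target)
Conditions: Dess–Martin periodinane (1.3 equiv), CH2Cl2, 0 °C to rt
Reagents that add atoms: none
Why: The Dess–Martin oxidation removes the auxiliary C2 stereocentre under near-neutral conditions that neither open the oxirane nor epimerise the α-acetoxy centre C1.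

**Compound list**
1 | 4-methylpent-3-en-1-ol | CC(C)=CCCO | starting material
2 | 4-methylpent-3-enal | CC(C)=CCC=O | intermediate
3 | ethynyltrimethylsilane | C#C[Si](C)(C)C | starting material
4 | (3S)-6-methyl-1-(trimethylsilyl)hept-5-en-1-yn-3-ol | C[Si](C)(C)C#C[C@@H](O)CC=C(C)C | intermediate
5 | (3S)-6-methylhept-5-en-1-yn-3-ol | C#C[C@@H](O)CC=C(C)C | intermediate
6 | but-2-yn-1-ol | CC#CCO | starting material
7 | sodium 2,2-bis(2-methoxyethoxy)-3-methyl-2,5-dihydro-1,2-oxaluminol-2-uide (cyclic alkenylalanate) | [Na+].CC1=CCO[Al-]1(OCCOC)OCCOC | intermediate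
8 | (2Z)-3-iodobut-2-en-1-ol | C/C(I)=C/CO | intermediate
9 | (2Z)-1-bromo-3-iodobut-2-ene | C/C(I)=C/CBr | intermediate
10 | bromomagnesium (1Z,3S)-1-(bromomagnesio)-2,6-dimethylhepta-1,5-dien-3-olate | Br[Mg]/C=C(/C)[C@@H](O[Mg]Br)CC=C(C)C | intermediate
11 | (5S,6Z,9Z)-10-iodo-2,6-dimethylundeca-2,6,9-trien-5-ol | C/C(I)=C/C/C=C(/C)[C@@H](O)CC=C(C)C | intermediate
12 | angelic anhydride, (2Z)-2-methylbut-2-enoic anhydride | C/C=C(/C)C(=O)OC(=O)/C(C)=C\C | starting material
13 | (5S,6Z,9Z)-10-iodo-2,6-dimethylundeca-2,6,9-trien-5-yl (2Z)-2-methylbut-2-enoate | C/C(I)=C/C/C=C(/C)[C@@H](OC(=O)/C(C)=C\C)CC=C(C)C | intermediate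
14 | 2-chloro-N-methoxy-N-methylacetamide | CON(C)C(=O)CCl | starting material
15 | (Z)-alkenylmagnesium chloride from 13 (MgCl in place of I, geometry retained) | C/C([Mg]Cl)=C/C/C=C(/C)[C@@H](OC(=O)/C(C)=C\C)CC=C(C)C | intermediate
16 | (5S,6Z,9Z)-12-chloro-2,6,10-trimethyl-11-oxododeca-2,6,9-trien-5-yl (2Z)-2-methylbut-2-enoate | C/C(C(=O)CCl)=C/C/C=C(/C)[C@@H](OC(=O)/C(C)=C\C)CC=C(C)C | intermediate
17 | (5S,6Z,9Z)-2,6,10-trimethyl-11,12-dioxododeca-2,6,9-trien-5-yl (2Z)-2-methylbut-2-enoate | C/C(C(=O)C=O)=C/C/C=C(/C)[C@@H](OC(=O)/C(C)=C\C)CC=C(C)C | intermediate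
18 | (3S)-2-[(1S,2S)-2-hydroxy-4-methyl-3-oxocyclohex-4-en-1-yl]-6-methylhepta-1,5-dien-3-yl (2Z)-2-methylbut-2-enoate | C=C([C@H](CC=C(C)C)OC(=O)/C(C)=C\C)[C@@H]1CC=C(C)C(=O)[C@H]1O | intermediate
19 | (3S)-2-[(1S,2S)-2-acetoxy-4-methyl-3-oxocyclohex-4-en-1-yl]-6-methylhepta-1,5-dien-3-yl (2Z)-2-methylbut-2-enoate | C=C([C@H](CC=C(C)C)OC(=O)/C(C)=C\C)[C@@H]1CC=C(C)C(=O)[C@H]1OC(C)=O | intermediate
20 | (3S)-2-[(1S,2S,3S)-2-acetoxy-3-hydroxy-4-methylcyclohex-4-en-1-yl]-6-methylhepta-1,5-dien-3-yl (2Z)-2-methylbut-2-enoate | C=C([C@H](CC=C(C)C)OC(=O)/C(C)=C\C)[C@@H]1CC=C(C)[C@H](O)[C@H]1OC(C)=O | intermediate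
21 | (3S)-2-[(1R,2R,3S,4S,6S)-3-acetoxy-2-hydroxy-1-methyl-7-oxabicyclo[4.1.0]heptan-4-yl]-6-methylhepta-1,5-dien-3-yl (2Z)-2-methylbut-2-enoate | C=C([C@H](CC=C(C)C)OC(=O)/C(C)=C\C)[C@@H]1C[C@@H]2O[C@]2(C)[C@H](O)[C@H]1OC(C)=O | intermediate
22 | (3S)-2-[(1S,3S,4S,6S)-3-acetoxy-1-methyl-2-oxo-7-oxabicyclo[4.1.0]heptan-4-yl]-6-methylhepta-1,5-dien-3-yl (2Z)-2-methylbut-2-enoate | C=C([C@H](CC=C(C)C)OC(=O)/C(C)=C\C)[C@@H]1C[C@@H]2O[C@]2(C)C(=O)[C@H]1OC(C)=O | target

**Total step count:** 12. **Longest linear sequence:** 10 (steps 1, 2, 5–12).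

**Three steps most likely to fail**

Step 9. The olefin is deactivated by the allylic angelate, the glyoxal is fragile, and there is no direct precedent for this closure. The fallback replaces the proton terminator by silicon. It sets out from 5.
- The carbomagnesiation of step 5 is run with Me3SiCH2MgCl to give the silylmethyl alkenylmagnesium F1. Allylation of this with 9 gives the allylsilane iodo alcohol F2.
- LiHMDS and 12 give the allylsilane angelate F3.
- i-PrMgCl·LiCl gives the allylsilane alkenylmagnesium chloride F4, and 14 converts it into the allylsilane chloroketone F5.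
- Kornblum oxidation gives the allylsilane ketoaldehyde F6.
- A MgBr2·OEt2-chelated intramolecular Hosomi–Sakurai closure (β-silyl cation, loss of silicon from C14) then forms the same C1–C6 bond and the C7=C14 olefin.

The fallback comes back to the route at 18, which is acetylated as in step 9.

Step 8. The Z enone and the skipped diene may isomerise under iodide and bicarbonate in DMSO. The fallback reaches the aldehyde level from an alcohol instead of a halide. It sets out from 13.
- Grignard 15 is acylated with 2-[(tert-butyldimethylsilyl)oxy]-N-methoxy-N-methylacetamide to the silyloxy ketone F7.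
- HF·pyridine frees the primary ketol F8.
- Cu(OAc)2 in MeOH (or Dess–Martin periodinane) oxidises the ketol.

The fallback comes back at 17.

Step 5. Excess MeMgBr competes for 9, and the capture of 10 may be slow or give SN2′ product. The fallback builds C6=C7 by olefination instead of carbometalation. It sets out from 5 and 9.
- Au(I)-catalysed Markovnikov hydration of 5 gives the α-hydroxy methyl ketone F9, and TBSCl/imidazole gives the silyloxy ketone F10.
- 9 alkylates methylenetriphenylphosphorane to the homoallylic phosphonium bromide F11, and NaHMDS gives the ylide F12.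
- The Z-selective Wittig reaction of unstabilised ylides with α-alkoxy ketones (−78 °C) joins F12 and F10 to the silyl ether F13, with C8 cis to C5.
- TBAF removes the silyl group.

The fallback comes back at 11.

**Further compounds**
F1 | step 9 | bromomagnesium (1E,3S)-1-(bromomagnesio)-6-methyl-2-[(trimethylsilyl)methyl]hepta-1,5-dien-3-olate (Mg cis to C8) | Br[Mg]/C=C(/C[Si](C)(C)C)[C@@H](O[Mg]Br)CC=C(C)C
F2 | step 9 | (5S,6E,9Z)-10-iodo-2-methyl-6-[(trimethylsilyl)methyl]undeca-2,6,9-trien-5-ol | C/C(I)=C/C/C=C(/C[Si](C)(C)C)[C@@H](O)CC=C(C)C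
F3 | step 9 | (5S,6E,9Z)-10-iodo-2-methyl-6-[(trimethylsilyl)methyl]undeca-2,6,9-trien-5-yl (2Z)-2-methylbut-2-enoate | C/C(I)=C/C/C=C(/C[Si](C)(C)C)[C@@H](OC(=O)/C(C)=C\C)CC=C(C)C
F4 | step 9 | alkenylmagnesium chloride from F3 (MgCl in place of I, geometry retained) | C/C([Mg]Cl)=C/C/C=C(/C[Si](C)(C)C)[C@@H](OC(=O)/C(C)=C\C)CC=C(C)C
F5 | step 9 | (5S,6E,9Z)-12-chloro-2,10-dimethyl-11-oxo-6-[(trimethylsilyl)methyl]dodeca-2,6,9-trien-5-yl (2Z)-2-methylbut-2-enoate | C/C(C(=O)CCl)=C/C/C=C(/C[Si](C)(C)C)[C@@H](OC(=O)/C(C)=C\C)CC=C(C)C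
F6 | step 9 | (5S,6E,9Z)-2,10-dimethyl-11,12-dioxo-6-[(trimethylsilyl)methyl]dodeca-2,6,9-trien-5-yl (2Z)-2-methylbut-2-enoate | C/C(C(=O)C=O)=C/C/C=C(/C[Si](C)(C)C)[C@@H](OC(=O)/C(C)=C\C)CC=C(C)C
F7 | step 8 | (5S,6Z,9Z)-12-[(tert-butyldimethylsilyl)oxy]-2,6,10-trimethyl-11-oxododeca-2,6,9-trien-5-yl (2Z)-2-methylbut-2-enoate | C/C(C(=O)CO[Si](C)(C)C(C)(C)C)=C/C/C=C(/C)[C@@H](OC(=O)/C(C)=C\C)CC=C(C)C
F8 | step 8 | (5S,6Z,9Z)-12-hydroxy-2,6,10-trimethyl-11-oxododeca-2,6,9-trien-5-yl (2Z)-2-methylbut-2-enoate | C/C(C(=O)CO)=C/C/C=C(/C)[C@@H](OC(=O)/C(C)=C\C)CC=C(C)C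
F9 | step 5 | (3S)-3-hydroxy-6-methylhept-5-en-2-one | CC(=O)[C@@H](O)CC=C(C)C
F10 | step 5 | (3S)-3-[(tert-butyldimethylsilyl)oxy]-6-methylhept-5-en-2-one | CC(=O)[C@@H](O[Si](C)(C)C(C)(C)C)CC=C(C)C
F11 | step 5 | [(3Z)-4-iodopent-3-en-1-yl]triphenylphosphonium bromide | C/C(I)=C/CC[P+](c1ccccc1)(c1ccccc1)c1ccccc1.[Br-]
F12 | step 5 | [(3Z)-4-iodopent-3-en-1-ylidene]triphenylphosphorane | C/C(I)=C/CC=P(c1ccccc1)(c1ccccc1)c1ccccc1
F13 | step 5 | tert-butyl{[(5S,6Z,9Z)-10-iodo-2,6-dimethylundeca-2,6,9-trien-5-yl]oxy}dimethylsilane | C/C(I)=C/C/C=C(/C)[C@@H](O[Si](C)(C)C(C)(C)C)CC=C(C)C
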